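What remains in the cedar run is the way in: its target stands at 69.5% after 3.00 min and at 44.9% after 8.00 min, so something keeps taking target away late in that run.

| flask | substrate | coupling partner | temperature | remark | time |
|---|---|---|---|---|---|
| birch | 0.060 M | 1.5 equiv | 5 °C | run made earlier |  |
| cedar | 0.24 M | 1.5 equiv | 25 °C | run made earlier |  |
| elm | 0.12 M | 3 equiv | 5 °C | run made earlier |  |
| epsilon | 0.12 M | 1.50 equiv | 40 °C |  | 3.0 min |
| eta | 0.12 M | 1.50 equiv | 10 °C |  | 3.0 min |
| theta | 0.12 M | 1.50 equiv | 25 °C |  | 3.0 min |

| run | time / min | target / % |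
|---|---|---|
| birch | 1.33 | 35.5 |
| birch | 3.00 | 55.9 |
| birch | 5.00 | 65.1 |
| birch | 8.00 | 70.3 |
| birch | 12.0 | 71.9 |
| birch | 25.0 | 67.1 |
| cedar | 0.500 | 82.7 |
| cedar | 1.33 | 82.2 |
| cedar | 3.00 | 69.5 |
| cedar | 4.00 | 63.4 |
| cedar | 6.00 | 52.8 |
| cedar | 8.00 | 44.9 |
| elm | 4.00 | 91.7 |
| elm | 8.00 | 87.0 |
| elm | 12.0 | 83.6 |
| elm | 15.0 | 80.5 |
| elm | 25.0 | 71.6 |

(readings scatter by 0.5 percentage points)

- in a conversion other conformer counts as not yet reacted

- the best flask by amount of target, in percent of the substrate charged; "all alike" if 1.5 percentage points covers them all (epsilon / eta / theta / all alike)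
- amount of target at the end, in percent of the substrate charged, epsilon
- amount of target at the end, in percent of the substrate charged, eta
- amount of target at the end, in percent of the substrate charged, theta

Begin with the main step, substrate plus coupling partner to target. Taken as second order, at fixed temperature and fixed equivalents, its extent follows concentration times time. Counting that step alone, theta, at 0.12 M, therefore reaches at 1.00 min what cedar, at 0.24 M, showed at 0.500 min: 82.7%.

Now add the loss. Frozen as a first-order process, the cedar tail gives the loss constant, the fraction of target lost per minute at 25 °C once coupling is largely over (an apparent first-order rate constant): 0.0874 min⁻¹. Over the remaining 2.00 min, this reckoning brings theta down to 69.4%.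

The rest is a shortfall in the peak. Elm holds 91.7% at 4.00 min, more than the highest birch reading of 71.9%, and birch has the lower partner concentration. Theta has half the partner concentration of cedar, so its peak may fall short of the cedar reading, and 69.4% is a figure before that further cut, which this reckoning does not size. The constant belongs to 25 °C, so this reckoning stops at theta.

The forecast holds that “The target decays first-order, independent of partner”. It expects 29% in epsilon, 76% in eta and 66% in theta, with eta best; its theta lies below the reckoning above.

The flasks give 65.9% in epsilon, 78.2% in eta and 69.2% in theta, and the best is eta.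

    substrate ⇌ other conformer (K = 0.450, k = 0.0100 s⁻¹, Ea = 80.0 kJ mol⁻¹, ΔH = −34.0 kJ mol⁻¹)
    substrate + coupling partner → target (k = 0.410 L mol⁻¹ s⁻¹, Ea = 58.0 kJ mol⁻¹)
    coupling partner + other conformer → isomer of the product A (k = 0.0560 L mol⁻¹ s⁻¹, Ea = 41.0 kJ mol⁻¹)
    coupling partner → decomposed reagent (k = 0.00180 s⁻¹, Ea = 82.0 kJ mol⁻¹)
    target ⇌ isomer of the product B (K = 2.60, k = 0.00210 s⁻¹, Ea = 80.0 kJ mol⁻¹, ΔH = −86.0 kJ mol⁻¹)
    (constants at 25 °C)

Epsilon is where the forecast and the flask part: its target still stands at 65.7% after 30.0 min, with 32.1% as isomer of the product B at 3.00 min. Between 1.50 min and 3.00 min, hot epsilon loses target at 0.0237 min⁻¹, less than the loss constant of 0.0874 min⁻¹ from the cooler cedar run. Theta read at 8.0 min is the second flask: starting from 69.2% at 3.0 min, the loss constant gives 44.7%, and the flask holds 45.8%.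

(The data are simulated for an exercise; scatter was added.)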